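I read this flask at 2.0 min, and I reckon with what is missing from the charge, not with what is made.

in all of them: solid substrate 0.050 M

| charge | reagent | remark | time |
|---|---|---|---|
| noon | 1 equiv | run made earlier |  |
| winter | 1.5 equiv | run made earlier |  |
| flask | 2.00 equiv |  | 2.0 min |

| run | time / min | target / % | solid product / % |
|---|---|---|---|
| noon | 0.500 | 42.2 | 27.4 |
| noon | 1.00 | 60.7 | 45.3 |
| noon | 1.33 | 65.2 | 50.1 |
| noon | 2.00 | 67.4 | 53.2 |
| noon | 2.50 | 68.2 | 53.3 |
| winter | 0.500 | 60.5 | 43.5 |
| winter | 1.00 | 81.6 | 66.5 |
| winter | 1.33 | 83.4 | 67.1 |
| winter | 2.00 | 82.8 | 68.2 |
| winter | 2.50 | 83.9 | 66.6 |

(scatter of a reading: 0.5 percentage points)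

- a species is counted by the solid substrate in it: one self-condensation product counts as two
- amounts and yields of target count solid product too
- given per volume of solution although it is solid: solid substrate, solid product
- the numbers in the tables scatter with a standard deviation of 0.5 percentage points
- what may be going on: solid substrate <-> dissolved substrate; dissolved substrate + reagent -> target; reagent -> side product; solid product <-> target; 2 solid substrate -> self-condensation product
- at the start none of the solid substrate is in solution
- dissolved substrate means what is dissolved; the solid is not counted in it

- amount of target and solid product together at 2.0 min, in percent of the solid substrate charged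
- concentration of dissolved substrate in solution at 2.0 min, in percent of saturation

In the winter run the target stops rising from 1.33 min on, and the readings from then on leave 16.6 % of the charge missing from target; this missing share at the plateau, as read, is the gap. I take it as self-condensation, whose pull on the solid substrate grows with [solid substrate]. From noon to winter, with the same charge of solid substrate, more reagent speeds the early target: at 0.500 min target reads 60.5 % in the winter run against 42.2 % at noon, a ratio of 1.43 for a ratio of reagent of 1.50. So I let the gap go with charge over equivalents, and for this flask I reckon 12.5 % missing, so 87.5 % of target in all forms. I expect that plateau before 2.0 min, with reagent still beside what is dissolved and [dissolved substrate] near zero. Leave the charge as it is: by this reckoning the gap grows with it.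

The forecast gives 88 % and 0.2 %, reasoning that “the substrate has run out”.

The flask gives 85.3 % and 0 %.

    solid substrate ⇌ dissolved substrate, rate k1*(cs1 - [dissolved substrate]) while solid is left; crystals form when [dissolved substrate] > cs1 (solubility = 3.60 mM, k = 1.10 s⁻¹)
    dissolved substrate + reagent → target (k = 8.00 L mol⁻¹ s⁻¹)
    reagent → side product (k = 0.0110 s⁻¹)
    solid product ⇌ target, rate k4*(cs4 - [target]) while solid is left; crystals form when [target] > cs4 (solubility = 7.50 mM, k = 1.70 s⁻¹)
    2 solid substrate → self-condensation product (k = 0.190 L mol⁻¹ s⁻¹)

In this flask 85.3 % of the charge goes into solution, more than the 14.7 % that goes into self-condensation product, and solid substrate stands at 0 % by 1.00 min. This flask misses 14.7 %, more than the 12.5 % I reckoned, and solid substrate is the limiting reagent, at 0 % with 13 % of the reagent's charge left at 2.00 min. For a neighbour flask at 0.013 M with the same equivalents, the gap gives 3.24 % missing; that flask gives 97.7 %, so 2.30 % missing.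

All runs are simulated with made-up constants; the scatter is artificial.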